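You read this flask at 5.0 h, so ask what must stand in it then, and let the run pass slowly up to that time.

J 0.050 M; time 5.0 h

    J + G → J.G (k1 = 0.35 M⁻¹ min⁻¹)
    J + Z ⇌ G + E (K2 = 2.2, k2 = 1.1 M⁻¹ min⁻¹)
    Z + G ⇌ Z.G, settled at all times (K3 = 310 M⁻¹)

1. the concentration of Z at which the part of the J that has reacted at 5.0 h is just 95 %, in M

1. First instants. Try a Z of 0.100 M. J then has a half-life of 6.30 min by the forward J + Z step, much shorter than the 5.0 h you have.

2. Middle. Each J that reacts frees a G. At the trial Z, K3 times Z is 31.0, so nearly all of that G sits as Z.G, and each J reacted costs you about two Z.

3. End. With 6.30 min far shorter than 5.0 h, I take J + Z ⇌ G + E as balanced. Setting the J + G step aside for now, the wanted end has J at 0.00250 M, and E and total G at 0.0475 M. The balance then gives r, free G over free Z, as K2 times J over E: 0.116. Together with K3, this gives free Z of 0.0348 M and free G of 0.00403 M. At that free Z, the forward half-life of J is 18.1 min, longer than at the start but still shorter than 5.0 h, so I keep the balance as my assumption for the end. Adding free Z, Z.G and E, I commit to a charge of 0.126 M.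

4. The neglected step. 8.19 h is the drain half-life, the pseudo-first-order half-life of J by J + G → J.G at that free G. It is longer than the run. At that end rate, the whole run carries off 0.00106 M, far less than the J charged, but that amount is 42.3 % of the 0.00250 M of J allowed to stand at the end, so I do not count it as nothing.

The forecast gives 0.115 M, lower than my figure, holding that “Z is used about two for one”.

The simulation gives 0.119 M. At 5.00 h, the half-life of J by the J + G step reads 8.2 h, beside the drain half-life of 8.19 h, and it is still longer than the run, having come down from 35 h at 0.101 h. Counting the forward rate of the reversible step alone, J + Z uses J 240 times as fast as J + G at 0.101 h, and 26 times as fast at 5.00 h.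

Its constants are those of an exercise; what happens was integrated by code.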